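(All runs are calculated with constants of no real substance.)

If you charge J with a surplus of L, you expect the J to be used up, and these flasks do not do that.

| flask | J | L | X | remark | time |
|---|---|---|---|---|---|
| noon | 0.17 M | 0.36 M | 0.85 M | run made earlier |  |
| autumn | 0.17 M | 0.71 M | 0.85 M | run made earlier |  |
| west | 0.17 M | 0.260 M | 0.850 M |  | 4.0 min |
| north-west | 0.17 M | 0.380 M | 0.850 M |  | 4.0 min |
| south-east | 0.17 M | 0.570 M | 0.850 M |  | 4.0 min |

- noon (time / min: J / %, Q / %): 0.167: 71.2, 30.5; 0.417: 61.6, 37.4; 0.833: 59.7, 41.2; 1.33: 58.2, 41.6; 1.50: 57.9, 39.4; 2.00: 57.3, 40.8; 3.00: 57.1, 44.4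
- autumn (time / min: J / %, Q / %): 0.250: 43.9, 55.6; 0.333: 40.3, 59.4; 0.500: 38.8, 61.0; 0.833: 38.7, 61.9; 1.33: 38.9, 59.8; 2.00: 37.2, 61.0; 3.00: 39.3, 61.2

(standard deviation of a reading: 1 percentage point)

- a reading or a percentage of Q counts all its forms, free or not

- which of these there is most of at the end, counted by the J in it, west (Q / J)
- which of these there is most of at the end, counted by the J in it, north-west (Q / J)
- which of these there is most of at the end, counted by the J in it, south-east (Q / J)
- amount of the one of these that there is most of at the end, in percent of the J charged, west
- amount of the one of these that there is most of at the end, in percent of the J charged, north-west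
- amount of the one of these that there is most of at the end, in percent of the J charged, south-east

Two numbers in the noon run don't seem to go together. L was charged at 2.12 times the J, yet the J reading stands at 57.1% at 3.00 min, after 57.3% at 2.00 min. If each J lost took one L, 0.287 M of L would still be there, so a lack of L does not explain the stop.

My reckoning is that the step runs both ways: the forward rate goes with J times L, the back rate with Q. Divide one rate by the other and time drops out, so where they are equal, Q over J, divided by free L, is a constant. Counting Q as the J gone, the last J reading gives 2.62 L mol⁻¹ for noon and 2.55 L mol⁻¹ for autumn, although autumn had twice the L. Their mean, 2.58 L mol⁻¹, is what I call the stopping quotient, an apparent equilibrium constant.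

The asked time 4.0 min is later than the last readings at 3.00 min, so I take each flask at its stop. There, the turned share of J over the unturned share equals the quotient times the L charged less the J turned. This puts Q at 34.2% in west, 44.1% in north-west and 55.1% in south-east.

The forecast, on the grounds that “A reversible J + L ⇌ Q fits well”, says J at 66% in west, J at 56% in north-west and Q at 55% in south-east.

The flasks give J at 66.3% in west, J at 56.5% in north-west and Q at 54.8% in south-east.

    J + L ⇌ Q (K = 2.90 L mol⁻¹, k = 0.160 L mol⁻¹ s⁻¹)
    X + L ⇌ E (K = 1.00 L mol⁻¹, k = 0.0500 L mol⁻¹ s⁻¹)
    X + Q ⇌ Z, settled at all times (K = 0.680 L mol⁻¹)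

West also holds E at 0.0865 M and Z at 11.3%, counted in Q, which the quotient does not name. Its result still gives a quotient of 2.50 L mol⁻¹, though 0.573 of the L so reckoned is free. The neighbouring flask is west with J raised to 0.43 M, so L stands at 0.605 equiv to J. The same reckoning with 2.58 L mol⁻¹ puts its Q at 27.1%. In that neighbouring flask, 0.572 of the reckoned L is free, and the flask ends with Q at 26.7%.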